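## Retrosynthetic overview

- The six-membered ring is never built. It is bought as 2-methoxy-5-methylphenol, carried as its MOM ether, and oxidised at its free para CH (ring C4) to the 1,4-benzoquinone in the last step, so no ring-forming step occurs.
- Key disconnection: side-chain bond C23′–C24′ (chain numbered from the ring CH2, C1′, to C40′). It is made by nickel-electrocatalytic decarboxylative alkenylation of an (E)-alkenyl iodide (arene plus C1′–C23′) with the N-hydroxyphthalimide ester of the acid that supplies C24′–C40′.
- Enabling feature: C23′ is the methyl-bearing sp2 carbon of the trisubstituted C22′=C23′ olefin, so it can be carried as an (E)-2-iodoalk-2-ene made from a methyl alkyne. C24′ is an unbranched CH2 followed by CH2 C25′, so its radical is primary and has no olefin within 5- or 6-exo reach.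
- Iodide half: ortho-lithiation/cupration of the aryl MOM ether and SN2 coupling with geranylgeranyl bromide, SeO2 oxidation of the terminal E-methyl group (C16′), bromide, sulfone alkylation with a C9 enyne sulfone from geranyl acetate (bond C16′–C17′), desulfonylation, hydrozirconation–iodination.
- Ester half: geranylgeranyl bromide plus the dianion of acetic acid, then the N-hydroxyphthalimide ester. All E-olefins come from geranylgeraniol and geranyl acetate except C22′=C23′, which is set by hydrozirconation.

Key step: step 16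

Remark: commercial all-E geranylgeraniol and (E)-geranyl acetate are assumed; the sulfone-bearing carbon made in step 11 is racemic and is removed in step 12, so the target has no stereocentre, only nine E-olefins.

## Route

Step 1
Reactants: 1 (2E,6E,10E)-geranylgeraniol
Product: 2 (2E,6E,10E)-geranylgeranyl bromide
Conditions: PBr3 (0.4 equiv), Et2O, 0 °C
Reagents that add atoms: phosphorus tribromide, BrP(Br)Br
Why: Bromination of the primary allylic alcohol by PBr3 at 0 °C goes through the phosphite ester and SN2 displacement by bromide at C1, so neither allylic transposition nor loss of the 2E geometry is expected.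

Step 2
Reactants: 3 2-methoxy-5-methylphenol
Product: 4 1-methoxy-2-(methoxymethoxy)-4-methylbenzene
Conditions: MOMCl, i-Pr2NEt, CH2Cl2, 0 °C → rt
Reagents that add atoms: chloromethyl methyl ether, COCCl
Why: Williamson-type O-alkylation of the phenol with the reactive chloromethyl ether gives the MOM acetal, which serves both as protecting group and as the strongest ortho-director on the ring.

Step 3
Reactants: 4 1-methoxy-2-(methoxymethoxy)-4-methylbenzene; 2 (2E,6E,10E)-geranylgeranyl bromide
Product: 7 1-methoxy-2-(methoxymethoxy)-4-methyl-3-[(2E,6E,10E)-3,7,11,15-tetramethylhexadeca-2,6,10,14-tetraen-1-yl]benzene, via aryllithium 5 (not isolated), via arylcopper 6 (not isolated)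
Conditions: n-BuLi, TMEDA, THF, 0 °C; CuBr·SMe2 (1.0 equiv), –78 °C; then 2, –78 → 0 °C
Reagents that add atoms: none
Why: Directed ortho-metalation, in which the chelating OMOM group outranks OMe as director and its only free ortho position is C3 (between OMOM and the methyl group), followed by Li→Cu transmetalation and SN2 allylation of the soft arylcopper by the primary allylic bromide (γ-attack would have to form a quaternary carbon), which keeps the 2E olefin.

Step 4
Reactants: 7 aryl geranylgeranyl MOM ether
Product: 8 (2E,6E,10E,14E)-16-[3-methoxy-2-(methoxymethoxy)-6-methylphenyl]-2,6,10,14-tetramethylhexadeca-2,6,10,14-tetraen-1-ol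
Conditions: SeO2 (0.2 equiv), t-BuOOH (3 equiv), salicylic acid (0.1 equiv), CH2Cl2, 0 °C → rt
Reagents that add atoms: selenium dioxide (oxygen carrier), O=[Se]=O; tert-butyl hydroperoxide (terminal oxidant), CC(C)(C)OO
Why: Sharpless–Umbreit allylic oxidation (SeO2 ene reaction, then [2,3]-sigmatropic shift) should select the most accessible and electron-rich olefin, the terminal gem-dimethyl unit, and within it the methyl group trans to the chain, so the new primary allylic alcohol is E; modest conversion with recovery of 7 is expected.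

Step 5
Reactants: 8 ω-hydroxy aryl tetraene
Product: 9 2-[(2E,6E,10E,14E)-16-bromo-3,7,11,15-tetramethylhexadeca-2,6,10,14-tetraen-1-yl]-4-methoxy-3-(methoxymethoxy)-1-methylbenzene
Conditions: CBr4, PPh3, CH2Cl2, 0 °C
Reagents that add atoms: carbon tetrabromide, BrC(Br)(Br)Br
Why: Appel bromination under neutral conditions converts the allylic alcohol to the bromide by SN2 attack on the oxyphosphonium ion without touching the MOM acetal or the olefin geometry.

Step 6
Reactants: 10 (E)-geranyl acetate
Product: 11 (2E)-3-methyl-6-oxohex-2-en-1-yl acetate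
Conditions: O3 (1.0 equiv), CH2Cl2/MeOH, –78 °C; Me2S, –78 °C → rt
Reagents that add atoms: ozone, [O-][O+]=O
Why: Ozone is an electrophile and should cleave only the electron-rich isopropylidene olefin, the C2=C3 olefin being deactivated by the allylic acetate (chemoselective ozonolysis with reductive work-up).

Step 7
Reactants: 11 (2E)-3-methyl-6-oxohex-2-en-1-yl acetate
Product: 13 (2E)-3-methylhept-2-en-6-yn-1-ol, via enyne acetate 12 (not isolated)
Conditions: dimethyl (1-diazo-2-oxopropyl)phosphonate, K2CO3, MeOH, 0 °C → rt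
Reagents that add atoms: dimethyl (1-diazo-2-oxopropyl)phosphonate, COP(=O)(OC)C(=[N+]=[N-])C(C)=O
Why: Seyferth–Gilbert homologation in the Ohira–Bestmann variant turns the aldehyde into the terminal alkyne under K2CO3/MeOH, and the same medium methanolyses the acetate, so the free allylic alcohol is obtained directly.

Step 8
Reactants: 13 (2E)-3-methylhept-2-en-6-yn-1-ol
Product: 15 (2E)-3-methyloct-2-en-6-yn-1-ol, via dilithium alkoxide acetylide 14 (not isolated)
Conditions: n-BuLi (2.1 equiv), THF, –78 → 0 °C; MeI (1.05 equiv), DMPU, –78 °C → rt; aq. NH4Cl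
Reagents that add atoms: iodomethane, CI
Why: In the O,C-dianion the acetylide carbon is by far the more nucleophilic site, so one equivalent of MeI should alkylate carbon selectively (acetylide alkylation), giving the methyl alkyne that later becomes C22′–C23′ with its methyl branch.

Step 9
Reactants: 15 (2E)-3-methyloct-2-en-6-yn-1-ol
Product: 16 (2E)-1-bromo-3-methyloct-2-en-6-yne
Conditions: PBr3 (0.4 equiv), Et2O, 0 °C
Reagents that add atoms: phosphorus tribromide, BrP(Br)Br
Why: PBr3 bromination of the primary allylic alcohol by SN2 displacement, as in step 1, keeps the 2E geometry and leaves the internal alkyne untouched.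

Step 10
Reactants: 16 (2E)-1-bromo-3-methyloct-2-en-6-yne
Product: 17 {[(2E)-3-methyloct-2-en-6-yn-1-yl]sulfonyl}benzene
Conditions: PhSO2Na, DMF, rt
Reagents that add atoms: sodium benzenesulfinate, [Na+].[O-]S(=O)c1ccccc1
Why: S-alkylation of the ambident sulfinate by the soft allylic bromide (SN2) gives the allylic phenyl sulfone, the carbanion-stabilising group needed for the chain junction.

Step 11
Reactants: 17 C9 enyne sulfone; 9 aryl ω-bromo tetraene
Product: 19 4-methoxy-3-(methoxymethoxy)-1-methyl-2-[(2E,6E,10E,14E,18E)-3,7,11,15,19-pentamethyl-17-(phenylsulfonyl)tetracosa-2,6,10,14,18-pentaen-22-yn-1-yl]benzene (racemic at the sulfone carbon), via lithiated sulfone 18 (not isolated)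
Conditions: n-BuLi (1.0 equiv), THF, –78 °C; then 9, –78 → –20 °C
Reagents that add atoms: none
Why: Alkylation of the α-sulfonyl allyl carbanion with the primary allylic bromide (Julia-type sulfone coupling of isoprenoids) forms the C16′–C17′ bond strictly α to sulfur, so both flanking E-olefins stay in place, and the new sulfone-bearing stereocentre at C17′ is formed as a racemate that is erased in step 12.

Step 12
Reactants: 19 aryl C24 sulfone
Product: 20 4-methoxy-3-(methoxymethoxy)-1-methyl-2-[(2E,6E,10E,14E,18E)-3,7,11,15,19-pentamethyltetracosa-2,6,10,14,18-pentaen-22-yn-1-yl]benzene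
Conditions: Pd(dppp)Cl2 (5 mol %), LiBHEt3 (2.5 equiv), THF, 0 °C
Reagents that add atoms: none
Why: Palladium-catalysed reductive desulfonylation, in which zerovalent palladium formed from Pd(dppp)Cl2 ionises the allylic sulfone to a π-allyl complex and hydride from LiBHEt3 is delivered to the less substituted terminus C17′, which keeps the C18′=C19′ olefin trisubstituted and E and leaves the unactivated alkyne untouched.

Step 13
Reactants: 20 aryl pentaenyne
Product: 22 2-[(2E,6E,10E,14E,18E,22E)-23-iodo-3,7,11,15,19-pentamethyltetracosa-2,6,10,14,18,22-hexaen-1-yl]-4-methoxy-3-(methoxymethoxy)-1-methylbenzene, via alkenylzirconocene chloride 21 (not isolated)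
Conditions: Cp2Zr(H)Cl (2.2 equiv), THF, 50 °C; then I2, THF, 0 °C, dark; aq. Na2S2O3
Reagents that add atoms: iodine, II
Why: Syn-hydrozirconation of the alkyne (the trisubstituted olefins should not react) under thermodynamic control by excess Cp2Zr(H)Cl places zirconium on the less hindered, methyl-bearing carbon C23′, and iodinolysis of the C–Zr bond with retention gives the (22′E)-alkenyl iodide.

Step 14
Reactants: 2 (2E,6E,10E)-geranylgeranyl bromide; 23 acetic acid
Product: 25 (4E,8E,12E)-5,9,13,17-tetramethyloctadeca-4,8,12,16-tetraenoic acid, via dilithium acetate dianion 24 (not isolated)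
Conditions: LiN(i-Pr)2 (2.1 equiv), THF/DMPU, 0 → 40 °C; then 2, 0 °C → rt; 1 M HCl
Reagents that add atoms: none
Why: The dilithium dianion of acetic acid (α-lithio carboxylate) is C-alkylated by the primary allylic bromide in an SN2 reaction, which adds C24′ and the carboxyl carbon that is later lost, without disturbing the E-olefins.

Step 15
Reactants: 25 C22 tetraenoic acid
Product: 26 1,3-dioxoisoindolin-2-yl (4E,8E,12E)-5,9,13,17-tetramethyloctadeca-4,8,12,16-tetraenoate
Conditions: N-hydroxyphthalimide, N,N′-diisopropylcarbodiimide, DMAP (cat.), CH2Cl2, rt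
Reagents that add atoms: N-hydroxyphthalimide, ON1C(=O)c2ccccc2C1=O
Why: Carbodiimide-mediated (Steglich-type) esterification with N-hydroxyphthalimide gives the redox-active ester under neutral conditions.

Step 16
Reactants: 22 aryl (22′E)-alkenyl iodide; 26 N-hydroxyphthalimide ester
Product: 27 4-methoxy-3-(methoxymethoxy)-1-methyl-2-[(2E,6E,10E,14E,18E,22E,26E,30E,34E)-3,7,11,15,19,23,27,31,35,39-decamethyltetraconta-2,6,10,14,18,22,26,30,34,38-decaen-1-yl]benzene
Conditions: NiCl2·6H2O (20 mol %), 2,2′-bipyridine (20 mol %), AgNO3 (0.3 equiv), 26 (2 equiv), DMF/THF, rt, undivided cell, Mg anode, reticulated vitreous carbon cathode, constant current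
Reagents that add atoms: none
Why: Cathodic reduction (AgNO3 first deposits silver nanoparticles on the carbon cathode, which keep the nickel catalyst active) turns NiCl2/2,2′-bipyridine into low-valent nickel that inserts into the C23′–I bond of 22 with retention, while single-electron reduction of the N-acyloxyphthalimide 26 releases phthalimide anion and CO2 and leaves the primary C24′ radical; capture of this radical at the alkenylnickel and reductive elimination from trivalent nickel forge the C23′–C24′ bond, the Mg anode supplying the electrons. The closest known reaction type is the nickel-electrocatalytic decarboxylative alkenylation of redox-active esters with alkenyl iodides, which has been used to join all-E polyprenyl chains at C(sp2)–C(sp3) bonds. No ring is closed and no stereocentre is created; the only stereochemical demand is retention of the 22′E geometry, which oxidative addition and reductive elimination at the sp2 carbon should deliver. The step needs cross-coupling to win over dimerisation of 22 and over reduction or dimerisation of the radical: the alkenyl iodide is the only carbon–halogen bond and the fastest electrophile for nickel, 26 is used in excess, and the radical is an unstabilised primary one that is captured quickly. The radical must also leave the trisubstituted olefins of both partners untouched: the nearest one, C26′=C27′, is homoallylic, so only a reversible 3-exo closure is open and no 5- or 6-exo path exists. The aryl MOM and methyl ethers are inert at the mild cathodic potential, which is why the quinone is carried through this step as a protected phenol.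

Step 17
Reactants: 27 MOM-protected decaprenyl arene
Product: 28 6-methoxy-3-methyl-2-[(2E,6E,10E,14E,18E,22E,26E,30E,34E)-3,7,11,15,19,23,27,31,35,39-decamethyltetraconta-2,6,10,14,18,22,26,30,34,38-decaen-1-yl]phenol
Conditions: HCl (0.5 M), MeOH/THF, rt
Reagents that add atoms: none
Why: Acid-catalysed acetal exchange with methanol removes the MOM group as dimethoxymethane under conditions dilute and cool enough that the isolated trisubstituted olefins should not be protonated and the ortho-prenyl phenol should not close to a chroman.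

Step 18
Reactants: 28 decaprenyl phenol
Product: 29 2-methoxy-5-methyl-6-[(2E,6E,10E,14E,18E,22E,26E,30E,34E)-3,7,11,15,19,23,27,31,35,39-decamethyltetraconta-2,6,10,14,18,22,26,30,34,38-decaen-1-yl]cyclohexa-2,5-diene-1,4-dione (CID25010748)
Conditions: Co(salen) (C16H14CoN2O2, divalent cobalt, 20 mol %), O2 (1 atm), DMF/THF, rt
Reagents that add atoms: dioxygen, O=O
Why: Cobalt–salen catalysed aerobic oxidation of a phenol to the para-quinone, in which the cobalt–superoxo species abstracts the phenolic hydrogen and O2 is delivered to the free para position C4, both ortho positions being blocked by OMe and the chain, so the 1,4-benzoquinone should form without attack on the allylic positions.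

## Compound list

1 | (2E,6E,10E)-3,7,11,15-tetramethylhexadeca-2,6,10,14-tetraen-1-ol (geranylgeraniol) | OC/C=C(\C)CC/C=C(\C)CC/C=C(\C)CCC=C(C)C | starting material
2 | (2E,6E,10E)-geranylgeranyl bromide | BrC/C=C(\C)CC/C=C(\C)CC/C=C(\C)CCC=C(C)C | intermediate
3 | 2-methoxy-5-methylphenol | COc1ccc(C)cc1O | starting material
4 | 1-methoxy-2-(methoxymethoxy)-4-methylbenzene | COCOc1cc(C)ccc1OC | intermediate
5 | 3-lithio derivative of 4 (aryllithium, formed in situ) | COCOc1c([Li])c(C)ccc1OC | intermediate
6 | 3-cuprio derivative of 4 (arylcopper, formed in situ) | COCOc1c([Cu])c(C)ccc1OC | intermediate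
7 | 1-methoxy-2-(methoxymethoxy)-4-methyl-3-[(2E,6E,10E)-3,7,11,15-tetramethylhexadeca-2,6,10,14-tetraen-1-yl]benzene | COCOc1c(C/C=C(\C)CC/C=C(\C)CC/C=C(\C)CCC=C(C)C)c(C)ccc1OC | intermediate
8 | (2E,6E,10E,14E)-16-[3-methoxy-2-(methoxymethoxy)-6-methylphenyl]-2,6,10,14-tetramethylhexadeca-2,6,10,14-tetraen-1-ol | COCOc1c(C/C=C(\C)CC/C=C(\C)CC/C=C(\C)CC/C=C(\C)CO)c(C)ccc1OC | intermediate
9 | 2-[(2E,6E,10E,14E)-16-bromo-3,7,11,15-tetramethylhexadeca-2,6,10,14-tetraen-1-yl]-4-methoxy-3-(methoxymethoxy)-1-methylbenzene | COCOc1c(C/C=C(\C)CC/C=C(\C)CC/C=C(\C)CC/C=C(\C)CBr)c(C)ccc1OC | intermediate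
10 | (2E)-3,7-dimethylocta-2,6-dien-1-yl acetate (geranyl acetate) | CC(=O)OC/C=C(\C)CCC=C(C)C | starting material
11 | (2E)-3-methyl-6-oxohex-2-en-1-yl acetate | CC(=O)OC/C=C(\C)CCC=O | intermediate
12 | (2E)-3-methylhept-2-en-6-yn-1-yl acetate (formed in situ) | CC(=O)OC/C=C(\C)CCC#C | intermediate
13 | (2E)-3-methylhept-2-en-6-yn-1-ol | OC/C=C(\C)CCC#C | intermediate
14 | dilithium alkoxide acetylide of 13 (formed in situ) | [Li]OC/C=C(\C)CCC#C[Li] | intermediate
15 | (2E)-3-methyloct-2-en-6-yn-1-ol | OC/C=C(\C)CCC#CC | intermediate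
16 | (2E)-1-bromo-3-methyloct-2-en-6-yne | BrC/C=C(\C)CCC#CC | intermediate
17 | {[(2E)-3-methyloct-2-en-6-yn-1-yl]sulfonyl}benzene | O=S(=O)(C/C=C(\C)CCC#CC)c1ccccc1 | intermediate
18 | α-lithio derivative of sulfone 17 (formed in situ) | [Li]C(/C=C(\C)CCC#CC)S(=O)(=O)c1ccccc1 | intermediate
19 | 4-methoxy-3-(methoxymethoxy)-1-methyl-2-[(2E,6E,10E,14E,18E)-3,7,11,15,19-pentamethyl-17-(phenylsulfonyl)tetracosa-2,6,10,14,18-pentaen-22-yn-1-yl]benzene (racemic) | COCOc1c(C/C=C(\C)CC/C=C(\C)CC/C=C(\C)CC/C=C(\C)CC(/C=C(\C)CCC#CC)S(=O)(=O)c2ccccc2)c(C)ccc1OC | intermediate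
20 | 4-methoxy-3-(methoxymethoxy)-1-methyl-2-[(2E,6E,10E,14E,18E)-3,7,11,15,19-pentamethyltetracosa-2,6,10,14,18-pentaen-22-yn-1-yl]benzene | COCOc1c(C/C=C(\C)CC/C=C(\C)CC/C=C(\C)CC/C=C(\C)CC/C=C(\C)CCC#CC)c(C)ccc1OC | intermediate
21 | (22E)-23-[chlorobis(cyclopentadienyl)zirconio] alkenyl derivative of 20 (formed in situ; cyclopentadienyl rings drawn σ-bonded) | COCOc1c(C/C=C(\C)CC/C=C(\C)CC/C=C(\C)CC/C=C(\C)CC/C=C(\C)CC/C=C(\C)[Zr](Cl)(C2C=CC=C2)C2C=CC=C2)c(C)ccc1OC | intermediate
22 | 2-[(2E,6E,10E,14E,18E,22E)-23-iodo-3,7,11,15,19-pentamethyltetracosa-2,6,10,14,18,22-hexaen-1-yl]-4-methoxy-3-(methoxymethoxy)-1-methylbenzene | COCOc1c(C/C=C(\C)CC/C=C(\C)CC/C=C(\C)CC/C=C(\C)CC/C=C(\C)CC/C=C(\C)I)c(C)ccc1OC | intermediate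
23 | acetic acid | CC(=O)O | starting material
24 | dilithium dianion of acetic acid (formed in situ) | [Li]CC(=O)O[Li] | intermediate
25 | (4E,8E,12E)-5,9,13,17-tetramethyloctadeca-4,8,12,16-tetraenoic acid | OC(=O)CC/C=C(\C)CC/C=C(\C)CC/C=C(\C)CCC=C(C)C | intermediate
26 | 1,3-dioxoisoindolin-2-yl (4E,8E,12E)-5,9,13,17-tetramethyloctadeca-4,8,12,16-tetraenoate | O=C(CC/C=C(\C)CC/C=C(\C)CC/C=C(\C)CCC=C(C)C)ON1C(=O)c2ccccc2C1=O | intermediate
27 | 4-methoxy-3-(methoxymethoxy)-1-methyl-2-[(all-E)-3,7,11,15,19,23,27,31,35,39-decamethyltetraconta-2,6,10,14,18,22,26,30,34,38-decaen-1-yl]benzene | COCOc1c(C/C=C(\C)CC/C=C(\C)CC/C=C(\C)CC/C=C(\C)CC/C=C(\C)CC/C=C(\C)CC/C=C(\C)CC/C=C(\C)CC/C=C(\C)CCC=C(C)C)c(C)ccc1OC | intermediate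
28 | 6-methoxy-3-methyl-2-[(all-E)-3,7,11,15,19,23,27,31,35,39-decamethyltetraconta-2,6,10,14,18,22,26,30,34,38-decaen-1-yl]phenol | COc1ccc(C)c(C/C=C(\C)CC/C=C(\C)CC/C=C(\C)CC/C=C(\C)CC/C=C(\C)CC/C=C(\C)CC/C=C(\C)CC/C=C(\C)CC/C=C(\C)CCC=C(C)C)c1O | intermediate
29 | 2-methoxy-5-methyl-6-[(all-E)-3,7,11,15,19,23,27,31,35,39-decamethyltetraconta-2,6,10,14,18,22,26,30,34,38-decaen-1-yl]cyclohexa-2,5-diene-1,4-dione (CID25010748) | COC1=CC(=O)C(C)=C(C/C=C(\C)CC/C=C(\C)CC/C=C(\C)CC/C=C(\C)CC/C=C(\C)CC/C=C(\C)CC/C=C(\C)CC/C=C(\C)CC/C=C(\C)CCC=C(C)C)C1=O | target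

## Step count and risks

Total step count: 18. Longest linear sequence: 11 steps (steps 6–13, then 16–18, from geranyl acetate).

Steps most likely to fail:

1. Step 16 (electroreductive coupling). The alkenylnickel intermediate may be diverted to protodeiodination or homocoupling and the radical lost to hydrogen abstraction, because both partners are very lipophilic and may be poorly solvated in the electrolyte. The fallback makes the same C23′–C24′ bond by a B-alkyl Suzuki–Miyaura coupling. It sets out from geranylgeraniol 1 and iodide 22. MnO2 oxidation of 1 gives geranylgeranial F1. Wittig methylenation (Ph3P=CH2, THF) gives the pentaene F2. 9-BBN-H should hydroborate only the terminal vinyl group of the 1,3-diene to the B-alkyl borane F3. F3 is coupled in the same flask with 22 [Pd(dppf)Cl2, AsPh3, Cs2CO3, DMF/THF/H2O, rt] with retention at the sp2 carbon. The fallback comes back to the route at 27.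

2. Step 13 (hydrozirconation–iodination on the hexaene). Equilibration of the alkenylzirconium regioisomers may stay incomplete, or the excess hydride may slowly engage chain olefins, and the resulting isomeric iodides could not be separated at this size. The fallback reverses the order of bond formation so that the iodide is purified while small. It sets out from enynol 15. The same Cp2Zr(H)Cl/I2 sequence gives (2E,6E)-7-iodo-3-methylocta-2,6-dien-1-ol F4, freed of its regioisomer by chromatography. F4 is coupled with ester 26 under the conditions of step 16 to give all-E hexaprenol F5. PBr3 gives hexaprenyl bromide F6, and PhSO2Na gives hexaprenyl phenyl sulfone F7. Lithiation of F7 (n-BuLi, THF, –78 °C) and alkylation with bromide 9 gives the coupled sulfone F8. Pd(dppp)Cl2/LiBHEt3 desulfonylation of F8 comes back to the route at 27, bypassing 16–22.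

3. Step 3 (directed metalation). Deprotonation may leak to the position ortho to the OMe group (C6 of 4), giving a regioisomeric arylcopper and an inseparable isomer of 7. The fallback fixes the metalation site with a halogen. It sets out from phenol 3. Amine-mediated ortho-bromination (NBS, i-Pr2NH cat., CH2Cl2), directed by the hydroxyl group to its only free ortho position, gives 2-bromo-6-methoxy-3-methylphenol F9. MOMCl/i-Pr2NEt gives the bromo MOM ether F10. Bromine–lithium exchange (n-BuLi, THF, –78 °C) comes back to the route at aryllithium 5.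

Further compounds

F1 | step 16 | (2E,6E,10E)-3,7,11,15-tetramethylhexadeca-2,6,10,14-tetraenal (geranylgeranial) | O=C/C=C(\C)CC/C=C(\C)CC/C=C(\C)CCC=C(C)C
F2 | step 16 | (3E,7E,11E)-4,8,12,16-tetramethylheptadeca-1,3,7,11,15-pentaene | C=C/C=C(\C)CC/C=C(\C)CC/C=C(\C)CCC=C(C)C
F3 | step 16 | 9-[(3E,7E,11E)-4,8,12,16-tetramethylheptadeca-3,7,11,15-tetraen-1-yl]-9-borabicyclo[3.3.1]nonane | B1(CC/C=C(\C)CC/C=C(\C)CC/C=C(\C)CCC=C(C)C)C2CCCC1CCC2
F4 | step 13 | (2E,6E)-7-iodo-3-methylocta-2,6-dien-1-ol | OC/C=C(\C)CC/C=C(\C)I
F5 | step 13 | (2E,6E,10E,14E,18E)-3,7,11,15,19,23-hexamethyltetracosa-2,6,10,14,18,22-hexaen-1-ol (all-E hexaprenol) | OC/C=C(\C)CC/C=C(\C)CC/C=C(\C)CC/C=C(\C)CC/C=C(\C)CCC=C(C)C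
F6 | step 13 | all-E hexaprenyl bromide | BrC/C=C(\C)CC/C=C(\C)CC/C=C(\C)CC/C=C(\C)CC/C=C(\C)CCC=C(C)C
F7 | step 13 | all-E hexaprenyl phenyl sulfone | O=S(=O)(C/C=C(\C)CC/C=C(\C)CC/C=C(\C)CC/C=C(\C)CC/C=C(\C)CCC=C(C)C)c1ccccc1
F8 | step 13 | 17′-(phenylsulfonyl) derivative of 27 (racemic) | COCOc1c(C/C=C(\C)CC/C=C(\C)CC/C=C(\C)CC/C=C(\C)CC(/C=C(\C)CC/C=C(\C)CC/C=C(\C)CC/C=C(\C)CC/C=C(\C)CCC=C(C)C)S(=O)(=O)c2ccccc2)c(C)ccc1OC
F9 | step 3 | 2-bromo-6-methoxy-3-methylphenol | COc1ccc(C)c(Br)c1O
F10 | step 3 | 2-bromo-4-methoxy-3-(methoxymethoxy)-1-methylbenzene | COCOc1c(Br)c(C)ccc1OC
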